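**Remarks on the chemistry**

- Ring A is the enolised acyl cyclohexanetrione, ring B the spiro cyclohexane, ring C the cyclopentane. The β-triketone is drawn as one enol tautomer, and all tautomers are treated as one compound.
- β denotes the face of the ring B/C bicycle that carries the ring C oxygen (in 31 also the ring B hydroxyl and the ring A carbonyl next to C(Me)(prenyl)). α is the opposite face (ring-fusion hydrogens, both carbinol methyl groups).
- (2R)-2-Methylbutanoic acid is taken as a commercial single enantiomer; the acyl side chain of 31 is (R).
- The (S) propargylic carbinol of 14 maps onto the ring C carbinol of 17 and of 31 with the same spatial arrangement of oxygen, methyl, CH2 and the former alkyne carbon. The precursor and product skeletons of the key step are consistent with each other and with the target.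
- In 22 the ring B hydroxyl is syn-axial to the lactone carbonyl. A shift of the lactone to that oxygen would leave the same carbonyl activated, so step 17 would still lead to 28.

## Structural features

The target is a spiro tricycle in which ring A, a 2-acylcyclohexane-1,3,5-trione held as an enol, shares one quaternary carbon with ring B, a cyclohexane that is cis-fused to ring C, a cyclopentane. Ring A also holds a quaternary carbon with methyl and prenyl between two carbonyls, and an (R)-2-methylbutanoyl group on the enolised carbon. Four stereocentres are contiguous, namely the ring C carbinol C(Me)(OH), the two ring-fusion CH carbons and the ring B carbinol C(Me)(OH), with both hydroxyls on the β face and both fusion hydrogens and both carbinol methyl groups on the α face. The spiro carbon is 1,3 to the ring B carbinol and to one fusion carbon and places the carbonyl bonded to C(Me)(prenyl) on the β face, whereas the C(Me)(prenyl) centre is 1,3 to the spiro carbon and has no stereocentre next to it. Fragile groups are the acidic β-triketone (O- versus C-alkylation, retro-Claisen cleavage), the two tertiary alcohols (dehydration under acid), the prenyl alkene (acid-induced cyclisation onto an enol oxygen) and the enolisable α-stereocentre of the acyl chain. The real difficulty is the correlation of the spiro centre and of C(Me)(prenyl) with the ring B/C array. The key step uses the fact that the six carbons of ring B pair up as the spiro carbon plus the CH2 next to the ring B carbinol, the other CH2 plus the fusion carbon bonded to it, and the second fusion carbon plus the ring B carbinol carbon, where the last two pairs are tied together by the three remaining atoms of ring C and so correspond to the two alkynes of a 1,6-diyne, while the first pair is a methylenemalonate. The route further exploits that the ring C oxygen and the ring A carbonyl next to C(Me)(prenyl) are both β and 1,3 across ring B, so that they can be tied as a six-membered lactone.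

## Logic of the disconnections

31 to 29 and 30. The bond from the quaternary ring A carbon to the prenyl CH2 is cut. It is the last C–C bond at a carbon flanked by two carbonyls, and the enolised trione is its own nucleophile. This removes five carbons and one stereocentre. The forward step needs C- rather than O-alkylation and a facial choice directed only by the distant spiro centre, which is the weakest control in the plan.

29 to 22 and 26. Two ring A bonds are cut: from the methyl-bearing carbon to the β-face carbonyl, and from the acyl-bearing carbon to the other carbonyl. Both carbonyls are the ester-level carbons already on the spiro carbon, and the three-carbon unit with its acyl group is a β-diketone used as its dianion. Ring A and the side chain arrive in one operation, and 22 has no enolisable hydrogen. The forward step demands that the terminal carbanion attacks the lactone carbonyl and not the methyl ester, and that deprotonation of 26 spares its stereogenic methine.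

26 to 24 and then 23. The bond from the central CH2 to the propanoyl carbonyl is cut, then the methyl–carbonyl bond, which leads to 23. The forward steps need kinetic enolisation on the methyl side and no racemisation.

22 to 21. The C–CH3 bond at the ring B carbinol is cut, leaving a ketone. The lactone of 21 locks ring B in a chair whose β face at the ketone is covered by two syn-axial carbons. The forward step needs a non-basic methyl nucleophile that prefers the ketone over lactone and ester.

21 to 19. The lactone C–O bond is cut and the ring C oxygen returns to its silyl ether. This makes the two esters equivalent again and removes the spiro stereocentre. In the forward direction only the cis-fused isomer with oxygen and ring B CH2 cis on ring C can close the lactone, so the spiro configuration is dictated by the ring C carbinol.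

19 to 18. The two ring-fusion C–H bonds are cut to give the tetrasubstituted enone. Both centres then come from one syn addition. The forward step must deliver hydrogen to the α face, anti to the silyloxy group.

18 to 17. The ketone is traced back to its ethyl dienol ether. The forward step is a mild hydrolysis that must keep the tertiary silyl ether.

17 to 14 and 16. Three bonds are cut: malonate carbon to the former terminal alkyne carbon, the ring-fusion C–C bond, and CH2 to the ethoxy-bearing carbon. Two rings fall away and an acyclic diyne and a two-carbon acceptor remain. The forward step needs cross-selectivity and one regiochemistry.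

16 to 15. The methylene carbon comes from a one-carbon aldehyde equivalent. The forward step must deliver a monomer that is used before it polymerises.

14 to 13 to 9 and 10. The diyne is cut at the sp3–sp bond next to the ynol ether, after the terminal alkyne has been masked by silicon. The forward alkylation needs a very reactive primary electrophile and no free alkyne C–H.

9 to 8 to 6 to 5 to 4. The primary alcohol is unmasked from its benzylic ether. The alkyne with its tertiary carbinol is traced to an epoxy chloride, the chloride to an epoxy alcohol and this to an (E)-allylic alcohol. The only stereocentre of the diyne then rests on a catalytic asymmetric epoxidation of a trisubstituted allylic alcohol; the carbinol C–O bond is never broken afterwards.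

4 to 2 to 1. The C–CH3 and C–CH2OH bonds on the alkene are cut back to a terminal alkyne; the ether protecting group is removed last. The forward step needs syn carbometalation so that the alkene is formed as the single (E) isomer.

## Other disconnections considered

Alternative 1: Ring A is cut at the CH–C(O) bond and at the bond from the spiro carbon to the carbonyl next to C(Me)(prenyl).
- Forward step: the methyl enolate of acetyl hydrindane A1 is C-acylated by the enantiopure malonyl acid chloride A2. The resulting β-diketone is deprotonated at the ring methine and closes onto the methyl ester to give A3.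
- In favour: C(Me)(prenyl) arrives as a fixed, non-epimerisable centre from A2. On this point the alternative is better than the chosen plan, whose late prenylation has only remote control. The final C-acylation is equally simple in both plans.
- Against: the spiro centre is formed by a fully substituted enolate attacking a neopentyl ester, with facial choice on ring B under substrate control only. The product of that closure has a non-enolisable 1,3-dicarbonyl at the new bond and can reopen by retro-Claisen cleavage. A1 must first be made with all four ring B/C stereocentres, and A2 needs a separate desymmetrisation.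
- Comparison: the chosen plan fixes the spiro centre by a lactone tether, which is more secure, but is weaker at C(Me)(prenyl). Step economy is similar at best, because A1 needs its own route.

Alternative 2: The bond from one fusion carbon to the future ring B carbinol carbon and the bond from the other fusion carbon to the CH2 next to the future spiro carbon are cut; no ring is formed.
- Forward step: CuBr·SMe2 (monovalent copper) with a chiral bisphosphine adds isopropenylmagnesium bromide A5 to cyclopent-2-en-1-one A4, and the enolate is trapped by 16 to give A6.
- In favour: three cheap components, one pot, and catalytic enantiocontrol of a well-precedented type. It needs no ynol ether. In material cost and in the robustness of its C–C bond formations it is better than the chosen key step.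
- Against: A6 is trans and must be epimerised next to the ketone to reach the cis fusion. Ring B is still open and must be closed by joining the malonate carbon to the alkene CH2 with oxygen delivered to the internal carbon. Both tertiary carbinols then depend on separate facial selections. Trapping with 16 competes with its polymerisation, a handling problem the chosen route shares.
- Comparison: the chosen plan closes both rings and sets the oxidation level of the ring B carbinol carbon in one step, so it is shorter from the key step onwards. It is less secure in regiochemistry.

Alternative 3: The CH2–CH2 bond of ring C is cut.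
- Forward step: flash vacuum pyrolysis of the ring B-fused siloxyvinylcyclopropane A7 gives A8 by a vinylcyclopropane–cyclopentene rearrangement.
- In favour: a unimolecular thermal step with unambiguous regiochemistry and no metal. On regiochemistry it is better than the chosen key step. The silyl enol ether of A8 marks the ring C carbinol carbon as a ketone for a convex-face methyl addition. The gem-diester endgame is the same as in the chosen plan.
- Against: the diradical pathway can scramble the ring-fusion centre. The method needs special apparatus and is hard to scale. A7 needs a stereocontrolled cyclopropanation on a ring B that already carries its carbinol. The second fusion hydrogen is set only later, by protonation.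
- Comparison: the chosen plan starts from an acyclic diyne and needs no preformed ring B, and it is shorter; Alternative 3 is longer.

Key step: step 10

## Route

Step 1
Reactants: 1 but-3-yn-1-ol
Product: 2 1-[(but-3-yn-1-yloxy)methyl]-4-methoxybenzene
Conditions: NaH, 4-MeOC6H4CH2Cl, Bu4NI (cat.), THF/DMF, 0 °C to rt
Reagents that add atoms: 4-methoxybenzyl chloride COc1ccc(CCl)cc1
Why: Williamson etherification of the primary alkoxide; the ether survives organoaluminium, organolithium and epoxidation conditions and is later removed oxidatively without touching silyl groups.

Step 2
Reactants: 2 1-[(but-3-yn-1-yloxy)methyl]-4-methoxybenzene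
Product: 4 (2E)-5-[(4-methoxybenzyl)oxy]-3-methylpent-2-en-1-ol, via alkenyldimethylalane 3 (not isolated)
Conditions: Me3Al, Cp2ZrCl2 (0.25 equiv), CH2Cl2, 0 °C to rt; then n-BuLi, (CH2O)n, THF, −78 °C to rt; aq. HCl
Reagents that add atoms: trimethylaluminium C[Al](C)C; paraformaldehyde (as formaldehyde) C=O
Why: Negishi zirconium-catalysed carboalumination adds methyl and aluminium syn across the terminal alkyne, and the alkenyl aluminate is hydroxymethylated with retention, so only the (E) allylic alcohol should form.

Step 3
Reactants: 4 (2E)-5-[(4-methoxybenzyl)oxy]-3-methylpent-2-en-1-ol
Product: 5 [(2S,3S)-3-{2-[(4-methoxybenzyl)oxy]ethyl}-3-methyloxiran-2-yl]methanol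
Conditions: Ti(OiPr)4 (10 mol%), L-(+)-diethyl tartrate (12 mol%), t-BuOOH, 4 Å MS, CH2Cl2, −20 °C
Reagents that add atoms: tert-butyl hydroperoxide CC(C)(C)OO
Why: Sharpless asymmetric epoxidation of a geraniol-type trisubstituted allylic alcohol; the L-(+)-tartrate complex is expected to give the (2S,3S) epoxide, whose quaternary carbon becomes the ring C carbinol.

Step 4
Reactants: 5 [(2S,3S)-3-{2-[(4-methoxybenzyl)oxy]ethyl}-3-methyloxiran-2-yl]methanol
Product: 6 (2S,3R)-3-(chloromethyl)-2-{2-[(4-methoxybenzyl)oxy]ethyl}-2-methyloxirane
Conditions: PPh3, CCl4, NaHCO3, reflux
Reagents that add atoms: carbon tetrachloride ClC(Cl)(Cl)Cl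
Why: Appel chlorination of the primary alcohol under buffered neutral conditions leaves the epoxide intact; the stereocentres are untouched and only the descriptor at the CH carbon changes.

Step 5
Reactants: 6 (2S,3R)-3-(chloromethyl)-2-{2-[(4-methoxybenzyl)oxy]ethyl}-2-methyloxirane
Product: 8 (3S)-5-[(4-methoxybenzyl)oxy]-3-methyl-1-(triethylsilyl)-3-[(triethylsilyl)oxy]pent-1-yne, via dilithium alkoxide acetylide 7 (not isolated)
Conditions: n-BuLi (3.3 equiv), THF, −78 to −30 °C; then Et3SiCl (2.6 equiv), −78 °C to rt
Reagents that add atoms: chlorotriethylsilane CC[Si](CC)(CC)Cl
Why: Base-induced fragmentation of a 2,3-epoxy chloride (epoxide-opening elimination, then dehydrochlorination) gives the tertiary propargylic alkoxide with the C–O bond of the stereocentre intact; both anionic sites are capped in the same flask, which protects the carbinol and masks the acidic alkyne C–H.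

Step 6
Reactants: 8 (3S)-5-[(4-methoxybenzyl)oxy]-3-methyl-1-(triethylsilyl)-3-[(triethylsilyl)oxy]pent-1-yne
Product: 9 (3S)-3-methyl-5-(triethylsilyl)-3-[(triethylsilyl)oxy]pent-4-yn-1-ol
Conditions: DDQ, CH2Cl2/pH 7 buffer, 0 °C
Reagents that add atoms: none
Why: Oxidative cleavage of the 4-methoxybenzyl ether under buffered conditions; the tertiary silyl ether and the silyl alkyne are inert to DDQ.

Step 7
Reactants: 9 (3S)-3-methyl-5-(triethylsilyl)-3-[(triethylsilyl)oxy]pent-4-yn-1-ol; 10 ethoxyethyne
Product: 13 (3S)-7-ethoxy-3-methyl-1-(triethylsilyl)-3-[(triethylsilyl)oxy]hepta-1,6-diyne, via triflate 11 (not isolated), via lithium ethoxyacetylide 12 (not isolated)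
Conditions: Tf2O, 2,6-lutidine, CH2Cl2, −78 °C; then 12 (from 10, n-BuLi, THF, −78 °C), THF, −78 to −20 °C
Reagents that add atoms: none
Why: SN2 alkylation of a lithium alkoxyacetylide by a primary triflate, the most reactive electrophile for this weakly nucleophilic acetylide; the silyl cap prevents proton exchange and self-alkylation at the other alkyne, and the silyl ether prevents oxetane formation.

Step 8
Reactants: 13 (3S)-7-ethoxy-3-methyl-1-(triethylsilyl)-3-[(triethylsilyl)oxy]hepta-1,6-diyne
Product: 14 (3S)-7-ethoxy-3-methyl-3-[(triethylsilyl)oxy]hepta-1,6-diyne
Conditions: K2CO3, MeOH, rt to 40 °C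
Reagents that add atoms: none
Why: Methoxide-mediated protodesilylation cleaves the C(sp)–Si bond, while the hindered tertiary silyl ether and the base-stable ynol ether should remain.

Step 9
Reactants: 15 dimethyl malonate
Product: 16 dimethyl methylenemalonate
Conditions: (CH2O)n, Cu(OAc)2 (cat.), KOAc (cat.), AcOH, 100 °C; distilled at reduced pressure directly before use
Reagents that add atoms: paraformaldehyde (as formaldehyde) C=O
Why: Knoevenagel methylenation; the monomer polymerises readily and is therefore cracked and used at once.

Step 10
Reactants: 14 (3S)-7-ethoxy-3-methyl-3-[(triethylsilyl)oxy]hepta-1,6-diyne; 16 dimethyl methylenemalonate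
Product: 17 dimethyl (1S)-4-ethoxy-1-methyl-1-[(triethylsilyl)oxy]-1,2,3,5-tetrahydro-6H-indene-6,6-dicarboxylate
Conditions: [Rh(cod)2]BF4 (10 mol%), rac-BINAP (10 mol%), H2 then Ar (activation), 16 (5 equiv), (CH2Cl)2, rt, 14 added over 2 h
Reagents that add atoms: none
Why: Hydrogenation of the cod ligands frees a cationic monovalent rhodium bisphosphine fragment that binds both alkynes of the 1,6-diyne and couples them oxidatively to a rhodacyclopentadiene. The closest known reaction type is the cationic rhodium/bisphosphine [2+2+2] cycloaddition of 1,6-diynes with 1,1-disubstituted electron-poor alkenes, which gives cyclohexa-1,3-dienes with a quaternary carbon. Ring C closes in the oxidative coupling, which joins the two internal alkyne carbons in a five-membered carbocycle. Ring B closes by migratory insertion of the alkene into a Rh–C bond followed by C–C reductive elimination. No stereocentre is formed; the silyl-protected carbinol lies outside the reacting bonds and passes unchanged, and the quaternary malonate carbon blocks aromatisation. The step needs cross- over homo-cycloaddition, which slow addition of the diyne into excess alkene should secure. It also needs one regiochemistry: the electron-rich α-ethoxyalkenyl–Rh bond should add to the acceptor CH2 and leave a stabilised rhodium malonate, and the bulky malonate carbon should then couple with the unsubstituted CH terminus rather than next to the ethoxy group. The silyl ether, chosen over the free carbinol, keeps the hydroxyl from adding to the activated ynol ether or to the Michael acceptor.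

Step 11
Reactants: 17 dimethyl (1S)-4-ethoxy-1-methyl-1-[(triethylsilyl)oxy]-1,2,3,5-tetrahydro-6H-indene-6,6-dicarboxylate
Product: 18 dimethyl (1S)-1-methyl-4-oxo-1-[(triethylsilyl)oxy]-1,2,3,4,5,7-hexahydro-6H-indene-6,6-dicarboxylate
Conditions: oxalic acid (0.5 M aq.), THF, 0 °C to rt
Reagents that add atoms: water O
Why: Hydrolysis of the 1-ethoxydiene; protonation at the diene terminus (or acid isomerisation of a β,γ-isomer) leads to the conjugated tetrasubstituted ring-fusion enone, and the mild acid should spare the tertiary silyl ether.

Step 12
Reactants: 18 dimethyl (1S)-1-methyl-4-oxo-1-[(triethylsilyl)oxy]-1,2,3,4,5,7-hexahydro-6H-indene-6,6-dicarboxylate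
Product: 19 dimethyl (1S)-1-methyl-4-oxo-1-[(triethylsilyl)oxy]octahydro-6H-indene-6,6-dicarboxylate, cis-fused, both ring-fusion hydrogens α (anti to the silyloxy group, syn to its methyl)
Conditions: H2 (5 bar), 10% Pd/C, EtOAc, rt
Reagents that add atoms: none
Why: Heterogeneous hydrogenation adds both hydrogens to one face, so the fusion is cis by mechanism; the catalyst surface should approach the face of the allylic quaternary carbon that carries methyl rather than the triethylsilyloxy group, and neutral conditions avoid epimerisation next to the ketone.

Step 13
Reactants: 19 dimethyl (1S)-1-methyl-4-oxo-1-[(triethylsilyl)oxy]octahydro-6H-indene-6,6-dicarboxylate (cis-fused)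
Product: 21 tricyclic keto lactone methyl ester (six-membered lactone from the ring C oxygen to the β ester of the malonate carbon), via tetrabutylammonium alkoxide 20 (not isolated)
Conditions: Bu4NF (1.2 equiv), THF, 0 °C to rt; aq. NH4Cl
Reagents that add atoms: none
Why: Fluoride desilylation frees a tertiary alkoxide that transesterifies the one ester on its own face (bicyclo[3.3.1] lactone from two 1,3-diaxial groups), so the malonate carbon becomes a stereocentre whose configuration is dictated by the ring C carbinol. Only the cis-fused isomer with oxygen and ring B CH2 cis on ring C can close, and the lactone then blocks epimerisation of the fusion.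

Step 14
Reactants: 21 tricyclic keto lactone methyl ester
Product: 22 tricyclic hydroxy lactone methyl ester (ring B carbinol: hydroxyl β, methyl α)
Conditions: CeCl3 (anhydrous), MeLi, THF, −78 °C; AcOH quench at −78 °C
Reagents that add atoms: methyllithium [Li]C
Why: Organocerium 1,2-addition (Imamoto conditions) is non-basic and prefers the ketone over lactone and ester. The lactone holds ring B in the chair in which the β face of the ketone is covered by the syn-axial lactone carbonyl and ring C carbon, so methyl should enter equatorially from the α face.

Step 15
Reactants: 23 (2R)-2-methylbutanoic acid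
Product: 24 (3R)-3-methylpentan-2-one
Conditions: MeLi (2.1 equiv), Et2O, 0 °C; poured into cold aq. HCl
Reagents that add atoms: methyllithium [Li]C
Why: Addition of methyllithium to the lithium carboxylate gives a stable geminal dialkoxide that releases the ketone only on work-up, so neither over-addition nor enolisation of the α-stereocentre should occur.

Step 16
Reactants: 24 (3R)-3-methylpentan-2-one
Product: 26 (6R)-6-methyloctane-3,5-dione, via lithium enolate 25 (not isolated)
Conditions: LiN(iPr)2 (1.05 equiv), THF, −78 °C; then EtC(O)N(OMe)Me, −78 to 0 °C; aq. NH4Cl
Reagents that add atoms: N-methoxy-N-methylpropanamide CCC(=O)N(C)OC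
Why: Kinetic deprotonation occurs at the methyl group and not at the stereogenic methine; acylation by the Weinreb amide stops at a chelated tetrahedral adduct, so the acidic β-diketone appears only on work-up and cannot quench the enolate.

Step 17
Reactants: 22 tricyclic hydroxy lactone methyl ester; 26 (6R)-6-methyloctane-3,5-dione
Product: 29 des-prenyl spiro trione (ring A complete, methyl-bearing ring A carbon still enolisable, both tertiary hydroxyls free), via dilithium dienolate 27 (not isolated), via open-chain triketone 28 (not isolated)
Conditions: 26 (3 equiv), LiN(iPr)2 (6.2 equiv), THF, −78 to 0 °C; then 22, −78 °C to rt, then 50 °C; cold aq. HCl (0.5 M)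
Reagents that add atoms: none
Why: Hauser-type β-diketone dianion acylation: the terminal carbanion attacks the lactone carbonyl, which is more electrophilic than the methyl ester and has no enolisable neighbour, and the liberated 1,3,5-triketone anion closes onto the remaining ester (intramolecular Claisen condensation). The lactone carbonyl becomes the ketone next to the methyl-bearing carbon, so the spiro configuration set in step 13 is transferred; the second deprotonation of 26 should occur at CH2 rather than at the more hindered stereogenic methine.

Step 18
Reactants: 29 des-prenyl spiro trione; 30 1-bromo-3-methylbut-2-ene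
Product: 31 CNP0236509.3
Conditions: 30 (1.3 equiv), NaOMe, MeOH, 0 °C to rt; chromatographic separation of the epimers at the new centre
Reagents that add atoms: none
Why: C-alkylation of the enolised acyl trione in a protic medium (as in the C-alkylation of acylfilicinic acids); the acyl-bearing carbon is blocked and the tertiary alcohols are not alkylated. The new quaternary centre is controlled only by 1,3-induction from the spiro centre, so a mixture of epimers is expected, and 31 is the epimer with prenyl on the face of ring A that carries the ring B CH2 bonded to the ring-fusion carbon.

## Compound list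

1 | but-3-yn-1-ol | C#CCCO | starting material
2 | 1-[(but-3-yn-1-yloxy)methyl]-4-methoxybenzene | C#CCCOCc1ccc(OC)cc1 | intermediate
3 | dimethyl[(1E)-4-[(4-methoxybenzyl)oxy]-2-methylbut-1-en-1-yl]alane, formed in the flask | C[Al](C)/C=C(\C)CCOCc1ccc(OC)cc1 | intermediate
4 | (2E)-5-[(4-methoxybenzyl)oxy]-3-methylpent-2-en-1-ol | OC/C=C(\C)CCOCc1ccc(OC)cc1 | intermediate
5 | [(2S,3S)-3-{2-[(4-methoxybenzyl)oxy]ethyl}-3-methyloxiran-2-yl]methanol | OC[C@@H]1O[C@@]1(C)CCOCc1ccc(OC)cc1 | intermediate
6 | (2S,3R)-3-(chloromethyl)-2-{2-[(4-methoxybenzyl)oxy]ethyl}-2-methyloxirane | ClC[C@@H]1O[C@@]1(C)CCOCc1ccc(OC)cc1 | intermediate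
7 | dilithium alkoxide acetylide of (3S)-5-[(4-methoxybenzyl)oxy]-3-methylpent-1-yn-3-ol, formed in the flask | [Li]C#C[C@@](C)(O[Li])CCOCc1ccc(OC)cc1 | intermediate
8 | (3S)-5-[(4-methoxybenzyl)oxy]-3-methyl-1-(triethylsilyl)-3-[(triethylsilyl)oxy]pent-1-yne | CC[Si](CC)(CC)C#C[C@@](C)(O[Si](CC)(CC)CC)CCOCc1ccc(OC)cc1 | intermediate
9 | (3S)-3-methyl-5-(triethylsilyl)-3-[(triethylsilyl)oxy]pent-4-yn-1-ol | CC[Si](CC)(CC)C#C[C@@](C)(O[Si](CC)(CC)CC)CCO | intermediate
10 | ethoxyethyne | CCOC#C | starting material
11 | primary triflate of 9, formed in the flask | CC[Si](CC)(CC)C#C[C@@](C)(O[Si](CC)(CC)CC)CCOS(=O)(=O)C(F)(F)F | intermediate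
12 | lithium ethoxyacetylide, formed in the flask | [Li]C#COCC | intermediate
13 | (3S)-7-ethoxy-3-methyl-1-(triethylsilyl)-3-[(triethylsilyl)oxy]hepta-1,6-diyne | CC[Si](CC)(CC)C#C[C@@](C)(O[Si](CC)(CC)CC)CCC#COCC | intermediate
14 | (3S)-7-ethoxy-3-methyl-3-[(triethylsilyl)oxy]hepta-1,6-diyne (triethylsilyl ether of 7-ethoxy-3-methylhepta-1,6-diyn-3-ol) | C#C[C@@](C)(O[Si](CC)(CC)CC)CCC#COCC | intermediate
15 | dimethyl malonate | COC(=O)CC(=O)OC | starting material
16 | dimethyl methylenemalonate | C=C(C(=O)OC)C(=O)OC | intermediate
17 | dimethyl (1S)-4-ethoxy-1-methyl-1-[(triethylsilyl)oxy]-1,2,3,5-tetrahydro-6H-indene-6,6-dicarboxylate (bicyclic dienol ether gem-diester) | COC(=O)C1(C(=O)OC)C=C2C(CC[C@]2(C)O[Si](CC)(CC)CC)=C(OCC)C1 | intermediate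
18 | dimethyl (1S)-1-methyl-4-oxo-1-[(triethylsilyl)oxy]-1,2,3,4,5,7-hexahydro-6H-indene-6,6-dicarboxylate (ring-fusion enone) | COC(=O)C1(C(=O)OC)CC2=C(CC[C@]2(C)O[Si](CC)(CC)CC)C(=O)C1 | intermediate
19 | cis-fused dimethyl (1S)-1-methyl-4-oxo-1-[(triethylsilyl)oxy]octahydro-6H-indene-6,6-dicarboxylate, fusion hydrogens anti to the silyloxy group | COC(=O)C1(C(=O)OC)C[C@@H]2[C@@H](CC[C@]2(C)O[Si](CC)(CC)CC)C(=O)C1 | intermediate
20 | tetrabutylammonium tertiary alkoxide of desilylated 19, formed in the flask | COC(=O)C1(C(=O)OC)C[C@@H]2[C@@H](CC[C@]2(C)[O-])C(=O)C1.CCCC[N+](CCCC)(CCCC)CCCC | intermediate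
21 | tricyclic keto lactone methyl ester (lactone from the ring C oxygen to the β ester; ketone at the future ring B carbinol carbon) | COC(=O)[C@@]1(C[C@@H]2[C@@H](CC[C@]2(C)O3)C(=O)C1)C3=O | intermediate
22 | tricyclic hydroxy lactone methyl ester (ring B carbinol with hydroxyl β and methyl α) | COC(=O)[C@@]1(C[C@@H]2[C@@H](CC[C@]2(C)O3)[C@@](C)(O)C1)C3=O | intermediate
23 | (2R)-2-methylbutanoic acid | CC[C@@H](C)C(=O)O | starting material
24 | (3R)-3-methylpentan-2-one | CC[C@@H](C)C(C)=O | intermediate
25 | lithium enolate of 24 on the methyl side, formed in the flask | CC[C@@H](C)C(=C)O[Li] | intermediate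
26 | (6R)-6-methyloctane-3,5-dione | CCC(=O)CC(=O)[C@H](C)CC | intermediate
27 | dilithium dienolate of 26, formed in the flask | CC[C@@H](C)C(O[Li])=CC(O[Li])=CC | intermediate
28 | open-chain triketone dihydroxy methyl ester from lactone opening (drawn neutral), formed in the flask | COC(=O)[C@]1(C(=O)C(C)C(=O)CC(=O)[C@H](C)CC)C[C@@H]2[C@@H](CC[C@]2(C)O)[C@@](C)(O)C1 | intermediate
29 | des-prenyl spiro trione, drawn as the dienol tautomer | CC[C@@H](C)C(=O)C1=C(O)C(C)=C(O)[C@]2(C[C@@H]3[C@@H](CC[C@]3(C)O)[C@@](C)(O)C2)C1=O | intermediate
30 | 1-bromo-3-methylbut-2-ene (prenyl bromide) | CC(C)=CCBr | starting material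
31 | CNP0236509.3 | CC[C@@H](C)C(=O)C1=C(O)[C@](C)(CC=C(C)C)C(=O)[C@]2(C[C@@H]3[C@@H](CC[C@]3(C)O)[C@@](C)(O)C2)C1=O | target

## Step count and least certain steps

Total step count: 18. Longest linear sequence: 15 (steps 1 to 8, 10 to 14, 17 and 18). Steps 9, 15 and 16 are side branches.

Step 10 (key step). The most likely failures are:
- coupling with the opposite orientation of the alkene, because a polar pairing of the ynol ether β-carbon with the acceptor CH2 opposes the steric preference;
- a Lewis-acid-type [2+2] addition of the ynol ether to the acceptor, or hydration of the ynol ether by the cationic catalyst;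
- homo-coupling of the diyne and polymerisation of 16.

The fallback abandons the cycloaddition and builds ring C by aldol condensation and ring B by malonate alkylation. It sets out from 9 by way of triflate 11 and returns at 18. Triflate 11 would alkylate the dilithium dianion of commercial dimethyl 2-(2-oxopropyl)malonate at its methyl carbon to give the keto malonate F1. K2CO3 in methanol would free the alkyne to give the terminal alkyne F2. Hydration with Ph3PAuNTf2 (monovalent gold) in wet dioxane would give the 1,6-diketone F3. Aldol condensation (pyrrolidine, AcOH) would close ring C as the acylcyclopentene F4, the five-membered mode being the only unstrained one. Allylic bromination of the ring methyl group (NBS) would give the bromide F5, and K2CO3 would close ring B by intramolecular malonate alkylation to 18.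

Step 12. The risk is poor facial selectivity: the oxygen of the silyl ether is small at its point of attachment, and the catalyst surface could approach the β face. The fallback replaces surface hydrogenation by nucleophilic 1,4-hydride delivery. It sets out from 18 and returns at 21. [(Ph3P)CuH]6 (monovalent copper) would add hydride to the ring-fusion β-carbon anti to the allylic C–O bond (Felkin-type control by the adjacent quaternary centre). Protonation of the enolate without control would give 19 together with its ring-fusion epimer, the trans-fused ketone F6. Under the fluoride conditions of step 13 the centre next to the ketone equilibrates, and only the cis isomer can lactonise, so both would converge on 21.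

Step 17. The risks are:
- slow attack of the secondary carbanion on the neopentyl lactone carbonyl;
- competing attack at the methyl ester, which would invert the spiro centre;
- partial deprotonation of 26 at its stereogenic methine, with loss of configuration;
- incomplete ring closure onto the hindered ester.

The fallback uses a simpler dianion and adds the acyl group last. It sets out from 22 and returns at 29. The dianion of methyl 3-oxopentanoate (NaH, then n-BuLi) would open the lactone and close ring A to the ester-substituted trione F7. Dealkoxycarbonylation (LiCl, wet DMSO, heat) would give the des-acyl trione F8. C-acylation with 23 (DCC, DMAP; O-acylation followed by DMAP-mediated O-to-C acyl shift at the unsubstituted ring carbon) would give 29.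

Step 18. The risks are poor facial selectivity at the new quaternary centre, because the only stereocentre near it is the spiro carbon with two similar CH2 arms, and some O-alkylation. The fallback replaces substrate control by catalyst control and makes no new compound. It sets out from 29 and returns at 31. Zerovalent palladium (Pd2(dba)3) with a chiral diamine-derived bisphosphine (Trost ligand, both enantiomers available) and prenyl acetate would generate a π-prenyl palladium complex. The trione enolate attacks it at the primary terminus inside the chiral pocket. O-allylation is reversible under these conditions. The ligand enantiomer that gives 31 would have to be identified in the first runs.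

## Further compounds

F1 | step 10 | dimethyl 2-[(6S)-6-methyl-2-oxo-8-(triethylsilyl)-6-[(triethylsilyl)oxy]oct-7-yn-1-yl]malonate | CC[Si](CC)(CC)C#C[C@@](C)(O[Si](CC)(CC)CC)CCCC(=O)CC(C(=O)OC)C(=O)OC
F2 | step 10 | dimethyl 2-[(6S)-6-methyl-2-oxo-6-[(triethylsilyl)oxy]oct-7-yn-1-yl]malonate | C#C[C@@](C)(O[Si](CC)(CC)CC)CCCC(=O)CC(C(=O)OC)C(=O)OC
F3 | step 10 | dimethyl 2-[(6S)-6-methyl-2,7-dioxo-6-[(triethylsilyl)oxy]octyl]malonate | CC(=O)[C@@](C)(O[Si](CC)(CC)CC)CCCC(=O)CC(C(=O)OC)C(=O)OC
F4 | step 10 | dimethyl 2-{2-[(3S)-2,3-dimethyl-3-[(triethylsilyl)oxy]cyclopent-1-en-1-yl]-2-oxoethyl}malonate | CC1=C(C(=O)CC(C(=O)OC)C(=O)OC)CC[C@]1(C)O[Si](CC)(CC)CC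
F5 | step 10 | dimethyl 2-{2-[(3S)-2-(bromomethyl)-3-methyl-3-[(triethylsilyl)oxy]cyclopent-1-en-1-yl]-2-oxoethyl}malonate | BrCC1=C(C(=O)CC(C(=O)OC)C(=O)OC)CC[C@]1(C)O[Si](CC)(CC)CC
F6 | step 12 | trans-fused ring-fusion epimer of 19 (epimeric at the carbon next to the ketone) | COC(=O)C1(C(=O)OC)C[C@@H]2[C@H](CC[C@]2(C)O[Si](CC)(CC)CC)C(=O)C1
F7 | step 17 | spiro trione with a methoxycarbonyl group in place of the acyl group, dienol tautomer | COC(=O)C1=C(O)C(C)=C(O)[C@]2(C[C@@H]3[C@@H](CC[C@]3(C)O)[C@@](C)(O)C2)C1=O
F8 | step 17 | des-acyl des-prenyl spiro trione, dienol tautomer | C1=C(O)C(C)=C(O)[C@]2(C[C@@H]3[C@@H](CC[C@]3(C)O)[C@@](C)(O)C2)C1=O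
F0 | step 18 | none | none
A1 | alternative 1 | acetyl cis-hydrindane bis(triethylsilyl ether), acetyl on the future spiro carbon (configuration at that carbon not defined) | CC(=O)C1C[C@@H]2[C@@H](CC[C@]2(C)O[Si](CC)(CC)CC)[C@@](C)(O[Si](CC)(CC)CC)C1
A2 | alternative 1 | methyl 2-(chlorocarbonyl)-2,5-dimethylhex-4-enoate, single enantiomer | ClC(=O)[C@](C)(CC=C(C)C)C(=O)OC
A3 | alternative 1 | des-acyl spiro trione bis(triethylsilyl ether) | C1=C(O)[C@](C)(CC=C(C)C)C(=O)[C@]2(C[C@@H]3[C@@H](CC[C@]3(C)O[Si](CC)(CC)CC)[C@@](C)(O[Si](CC)(CC)CC)C2)C1=O
A4 | alternative 2 | cyclopent-2-en-1-one | O=C1C=CCC1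
A5 | alternative 2 | isopropenylmagnesium bromide | CC(=C)[Mg]Br
A6 | alternative 2 | dimethyl trans-[(2-isopropenyl-5-oxocyclopentyl)methyl]malonate | COC(=O)C(C[C@H]1[C@@H](CCC1=O)C(C)=C)C(=O)OC
A7 | alternative 3 | ring B-fused 1-[1-(trimethylsilyloxy)vinyl]cyclopropane gem-diester | COC(=O)C1(C(=O)OC)C[C@@]2(C(=C)O[Si](C)(C)C)C[C@H]2[C@@](C)(O[Si](C)(C)C)C1
A8 | alternative 3 | hydrindene silyl enol ether gem-diester | COC(=O)C1(C(=O)OC)CC2=C(O[Si](C)(C)C)CC[C@H]2[C@@](C)(O[Si](C)(C)C)C1
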